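## Analysis of the target

The target is a 7,9'-epoxylignan of the lariciresinol type. It has one oxolane ring (O1, C2, C3, C4, C5) carrying a 3,4-dihydroxyphenyl group (ring A) at C2, an acetoxymethyl arm at C3 and a 4-hydroxy-3-methoxybenzyl group (ring B) at C4; C5 is an unsubstituted CH2. The three stereocentres are contiguous and (2S,3R,4R): the aryl group at C2 is trans to the C3 arm, and the arm is cis to the C4 benzyl group. Sensitive points are the free catechol and guaiacol units (oxidation, base) and the primary acetate beside three phenols (acyl transfer, solvolysis). The most delicate is the C2–O1 bond, a benzylic ether activated by oxygen donors on ring A: it ionises under acid (epimerisation at C2, ring opening, capture by ring B) and can be hydrogenolysed. The difficulty is to combine the 2,3-trans with the less stable 3,4-cis relationship in one absolute sense, to form C2–O1 without a free benzylic cation, and to finish with one acylated aliphatic hydroxyl next to three free phenols. The strategy rests on the position of O1 between the aryl-bearing C2 and the methylene C5. With O1 removed, C2, C3, C4 and C5 form a four-membered carbocycle, the 2-aryl-3-substituted cyclobutanone 12 with its carbonyl at C5, and oxygen can be put back between C5 and C2 by a stereoretentive migration. C2–C3 and C4–C5 can then be made together in a cycloaddition, the 2,3-trans relationship is settled by equilibration next to the ketone, and the lactone carbonyl that appears at C5 activates C4 for the attachment of ring B.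

## Retrosynthetic reasoning

**22 from 21.** The last operation adds hydrogen only: the C4–H and benzylic C–H bonds (saturation of an exocyclic benzylidene) and the three phenolic O–H bonds (loss of benzyl groups) are made in one catalytic hydrogenation of 21. This lets all three phenols travel as identical benzyl ethers. It also creates the C4 stereocentre last, when the C3 arm is in place to shield one face. The forward step must deliver hydrogen anti to the arm and must spare the C2–O1 bond.

**21 from 19 via 20.** The acetate cannot survive amide bases or hydride reagents, so the arm oxygen is carried as a triisopropylsilyl ether and exchanged for acetate (19 to 20 to 21) only after the ring is built. The exchange comes before debenzylation, so acetylation meets no free phenol.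

**19 from 17 via 18.** The O1–C5 bond is cut and C5 is raised to the carboxyl level. Forward, lactone 17 is reduced to diol 18 and the ether is closed by dehydration at the primary allylic carbon C5, with the C2 oxygen as nucleophile. The C2–O bond made in the key step is therefore never broken. A Lewis-acid/silane deoxygenation of a lactol was not chosen because it would ionise the electron-rich benzylic ether.

**17 from 13 and 14.** The bond between C4 and the benzylic carbon of ring B is cut as an aldol condensation of lactone 13 with aldehyde 14 (through adducts 15 and 16). The only enolisable position of 13 is C4. A direct enolate benzylation would place the benzyl group trans to the arm, which is the wrong relationship, whereas a benzylidene defers the C4 configuration to the hydrogenation.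

**13 from 12 (key disconnection).** O1 is removed from between C2 and C5, giving the trans cyclobutanone 12. Forward, a buffered peracid inserts oxygen between the carbonyl carbon and the aryl-bearing carbon. This forms O1–C2 and O1–C5, expands the ring to the γ-lactone and transfers the C2 configuration unchanged. Cutting here converts a heterocycle with three different ring carbons into a carbocycle that a single cycloaddition can assemble.

**12 from 6 and 8.** The cyclobutanone is cut at C2–C3 and C4–C5 into the keteniminium ion 9 derived from amide 6 and the alkene 8. The electrophilic central carbon (future C5) bonds to the CH2 terminus of 8 (future C4) and the enamine carbon (future C2) to the internal alkene carbon (future C3), which places the silyloxymethyl arm at C3. The C2-symmetric amine 4 in 6 selects the alkene face and so sets C3. Hydrolysis of iminium salt 10 and base equilibration of the crude ketone 11 give the trans isomer 12.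

**6, 3 and 8 from 1, 4 and 7.** Amide 6 comes from acid 3 (via chloride 5) and amine 4. Acid 3 comes from 3,4-dihydroxyphenylacetic acid 1 by exhaustive benzylation and saponification of ester 2. Alkene 8 comes from allyl alcohol 7 by silylation.

## Alternatives that were turned down

**Alternative 1:** The lactone is cut at C2–C3 and at the acyl C5–O1 bond, leading back to aldehyde A2 and the (Z)-configured 2-ethoxycarbonyl allylboronate A3.
- Forward key step: a chiral phosphoric acid activates the boronate. In the chair transition state the γ-silyloxymethyl group and the aryl group are both equatorial, and the anti borate closes onto the ester to give the trans α-methylene lactone A1.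
- For: C2, C3 and the lactone are formed in one catalytic, auxiliary-free operation. A1 is at the same oxidation level as lactone 13, so on paper this route reaches the lactone in fewer steps than the chosen one.
- Against: the allyl unit of A3 is conjugated to an ester and is a weak nucleophile, and A2 is an electron-rich, weakly electrophilic aldehyde. The addition would need forcing acid activation, under which a catalyst-bound, selective transition state is not assured. The stereodefined trisubstituted alkene of A3 needs several steps of its own. A1 has a bare methylene at C4, so ring B must still be attached by arylation of the exocyclic alkene, where β-hydride elimination toward the ring would move the double bond to C3–C4 and erase the C3 stereocentre. The same lactone-to-ether and hydrogenation steps follow.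
- Comparison: the chosen route is longer to the lactone and uses a stoichiometric auxiliary. In exchange, the skeleton is assembled by a strongly electrophilic keteniminium ion and ring B enters by an ordinary enolate aldol on 13.

**Alternative 2:** C2–C3 and the C4–benzyl bond are cut.
- Forward key step: the lithiated dithiane A6 adds to the β-carbon of the menthyloxy butenolide A5 on the face away from the menthyloxy group. The lactone enolate is trapped in the same flask by benzyl bromide A7, trans to the new substituent, giving A4.
- For: the tandem addition–alkylation is reliable, and the auxiliary is cheap and of the natural menthyl series. C3 and C4 are fixed in one step. The 3,4-cis relationship of the target is encoded as the easily reached trans relationship of A4, because the oxolane is later re-formed through other atoms (the acetal carbon becomes the C3 arm, the lactone carbonyl becomes C5). On this point, and probably on step count, it is stronger than the chosen strategy, which must win the C4 configuration in a face-selective hydrogenation.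
- Against: C2 leaves the key step as a dithioketal. It must be unmasked with oxidising or thiophilic reagents in the presence of three benzyl ethers and two electron-rich rings. The resulting aryl ketone is reduced without control. C2–O1 is then closed from a triol through a benzylic cation, so the C2 configuration rests on thermodynamic preference alone, and ring B can capture the cation to give a cyclolignan.
- Comparison: the chosen strategy makes C2–O1 by a stereospecific carbon-to-oxygen shift from a centre already fixed trans to the arm, with no cation at C2 at any stage. The C3 arm is distinguished from C5 from the first C–C bond onwards.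

**Alternative 3:** Only O1–C2 is cut, back to the (2R,3R)-dibenzylbutanediol A9, which has one free para-phenol.
- Forward key step: a quinone oxidant (or an anode) converts the para-hydroxybenzyl unit into a quinone methide, and the distal primary hydroxyl adds to its terminus in a 5-exo closure to give A8.
- For: the step is biomimetic and short. C3 and C4 come from a trans-dibenzylbutyrolactone precursor, so the 3,4-cis relationship again costs nothing, and the acid-sensitive ring is formed late.
- Against: A9 needs two differently protected but electronically similar aryl rings and its own asymmetric synthesis. The oxidant must distinguish the rings. The new benzylic ether of A8 still has a free para-phenol and can be oxidised again. Ring B can compete with the hydroxyl for the quinone methide, and C2 is set only by reversible addition. The phenol freed for the key step also prevents a clean mono-acetylation of the primary hydroxyl, which costs protecting-group steps at the end.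
- Comparison: the chosen route is longer before its key step. In exchange, all three phenols stay benzylated until the last step, the oxidant meets a single reactive site (a strained ketone), and C2 is defined before the oxygen is introduced.

Key step: step 5

Remark on the chemistry (assumption): the sense of induction of the (2S,5S)-2,5-dimethylpyrrolidine auxiliary in step 4 is taken from a steric model (alkene approaching the keteniminium carbon on the hydrogen side, away from the nearer ring methyl group, with the silyloxymethyl arm turned outwards). It must be confirmed on 12; if the antipode forms, (2R,5R)-2,5-dimethylpyrrolidine is used in step 2 and nothing else changes. Amine 4 and aldehyde 14 are taken as purchased.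

## Route

Step 1
Reactants: 1 3,4-dihydroxyphenylacetic acid
Product: 3 3,4-bis(benzyloxy)phenylacetic acid, via benzyl 3,4-bis(benzyloxy)phenylacetate 2 (not isolated)
Conditions: BnBr (3.5 equiv), K2CO3, DMF, 60 °C, N2; then NaOH, THF/MeOH/H2O, 60 °C; 1 M HCl to pH 2
Reagents that add atoms: benzyl bromide, BrCc1ccccc1; sodium hydroxide, [Na+].[OH-] (oxygen of the regenerated carboxyl OH)
Why: Williamson O-alkylation of both phenols and the carboxylate, followed by saponification of the benzyl ester only, since aryl benzyl ethers are inert to hydroxide; no stereocentre is involved.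

Step 2
Reactants: 3 3,4-bis(benzyloxy)phenylacetic acid; 4 (2S,5S)-2,5-dimethylpyrrolidine
Product: 6 2-[3,4-bis(benzyloxy)phenyl]-1-[(2S,5S)-2,5-dimethylpyrrolidin-1-yl]ethan-1-one, via 3,4-bis(benzyloxy)phenylacetyl chloride 5 (not isolated)
Conditions: (COCl)2, DMF (cat.), CH2Cl2, 0 °C → rt; concentrate; then 4, Et3N, CH2Cl2, 0 °C → rt
Reagents that add atoms: oxalyl chloride, ClC(=O)C(=O)Cl (chlorine of intermediate 5 only; none of its atoms remain in 6)
Why: Acid chloride formation and N-acylation (Schotten–Baumann type); the acid chloride is reactive enough for the hindered secondary amine, and the stereocentres of 4 are not touched.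

Step 3
Reactants: 7 allyl alcohol
Product: 8 triisopropyl(prop-2-en-1-yloxy)silane
Conditions: i-Pr3SiCl, imidazole, DMF, rt
Reagents that add atoms: triisopropylsilyl chloride, CC(C)[Si](Cl)(C(C)C)C(C)C
Why: Standard imidazole-mediated silylation of a primary alcohol; the triisopropylsilyl ether is chosen because it withstands triflate salts, amide bases and aluminium hydrides later in the route.

Step 4
Reactants: 6 2-[3,4-bis(benzyloxy)phenyl]-1-[(2S,5S)-2,5-dimethylpyrrolidin-1-yl]ethan-1-one; 8 triisopropyl(prop-2-en-1-yloxy)silane
Product: 12 (2S,3S)-2-[3,4-bis(benzyloxy)phenyl]-3-{[(triisopropylsilyl)oxy]methyl}cyclobutan-1-one, via keteniminium triflate 9 (not isolated), via cyclobutaniminium triflate 10 (not isolated), via cyclobutanone C2-epimer mixture 11 (not isolated)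
Conditions: Tf2O (1.2 equiv), 8 (4 equiv), ClCH2CH2Cl, −20 °C; 2,4,6-collidine (1.3 equiv) added slowly, then 80 °C; then sat. aq. NaHCO3, rt; crude ketone: DBU (0.2 equiv), CH2Cl2, rt, N2
Reagents that add atoms: water, O (carbonyl oxygen of 11 and 12); trifluoromethanesulfonic anhydride, O=S(=O)(OS(=O)(=O)C(F)(F)F)C(F)(F)F (triflate counter-ion of intermediates 9 and 10 only)
Why: Keteniminium–alkene [2+2] cycloaddition: O-triflation of 6 and elimination give 9, whose central carbon is attacked by the CH2 terminus of 8 (the more stabilised cation develops at the internal carbon), and collapse onto the enamine carbon closes the four-membered ring with the arm at C3, the C2-symmetric auxiliary selecting the alkene face and so setting C3 as (3S). Hydrolysis releases the ketone and amine 4, and DBU equilibrates the acidic aryl-bearing C2 through the enol to the more stable trans (2S,3S) isomer.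

Step 5
Reactants: 12 (2S,3S)-2-[3,4-bis(benzyloxy)phenyl]-3-{[(triisopropylsilyl)oxy]methyl}cyclobutan-1-one
Product: 13 (4R,5S)-5-[3,4-bis(benzyloxy)phenyl]-4-{[(triisopropylsilyl)oxy]methyl}dihydrofuran-2(3H)-one
Conditions: mCPBA (1.3 equiv), NaHCO3 (3 equiv), CH2Cl2, 0 °C → rt
Reagents that add atoms: 3-chloroperbenzoic acid (mCPBA), OOC(=O)c1cccc(Cl)c1
Why: Baeyer–Villiger oxidation: the peracid adds to the strained, unhindered carbonyl of 12 to give a tetrahedral peroxyester adduct. In this adduct the ring bond from the carbonyl carbon to C2 migrates to oxygen as 3-chlorobenzoate leaves; C2 is secondary, benzylic and attached to an electron-rich ring, so it carries the developing positive charge far better than the C4 methylene, which secures the required regiochemistry (oxygen between the carbonyl carbon and the aryl-bearing carbon, forming O1–C2 and O1–C5 of the target). The closest known reaction type is the peracid oxidation of 2-aryl- and 2-alkylcyclobutanones to γ-substituted γ-butyrolactones. The five-membered lactone is not closed by an exo or endo cyclisation but by ring expansion, a 1,2-shift of carbon to oxygen that enlarges the four-membered ring by one atom and is driven by release of strain. No stereocentre is created: the migrating carbon keeps its configuration, so (2S) of 12 becomes (5S) of 13, and C3 of 12 is untouched (its descriptor becomes 4R only through a change of substituent priorities). The step needs chemoselectivity for the ketone over the two benzyloxy-substituted rings and the silyl ether; strain-accelerated carbonyl addition at 0 °C outruns arene oxidation, and the NaHCO3 buffer keeps 3-chlorobenzoic acid from ionising the new benzylic C–O bond.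

Step 6
Reactants: 13 (4R,5S)-5-[3,4-bis(benzyloxy)phenyl]-4-{[(triisopropylsilyl)oxy]methyl}dihydrofuran-2(3H)-one; 14 4-(benzyloxy)-3-methoxybenzaldehyde
Product: 15 (4R,5S)-5-[3,4-bis(benzyloxy)phenyl]-3-{[4-(benzyloxy)-3-methoxyphenyl](hydroxy)methyl}-4-{[(triisopropylsilyl)oxy]methyl}dihydrofuran-2(3H)-one (mixture of diastereomers at C3 and the carbinol carbon)
Conditions: LiN(i-Pr)2 (1.15 equiv), THF, −78 °C; then 14 (1.2 equiv), −78 °C; sat. aq. NH4Cl
Reagents that add atoms: none
Why: Lithium enolate aldol addition at the only enolisable position of the lactone (the future C4); the enolate has no leaving group on its β-carbon, so it does not fragment, and the two new stereocentres are removed in the next step.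

Step 7
Reactants: 15 (4R,5S)-5-[3,4-bis(benzyloxy)phenyl]-3-{[4-(benzyloxy)-3-methoxyphenyl](hydroxy)methyl}-4-{[(triisopropylsilyl)oxy]methyl}dihydrofuran-2(3H)-one
Product: 17 (3E,4R,5S)-5-[3,4-bis(benzyloxy)phenyl]-3-{[4-(benzyloxy)-3-methoxyphenyl]methylidene}-4-{[(triisopropylsilyl)oxy]methyl}dihydrofuran-2(3H)-one, via aldol acetate 16 (not isolated)
Conditions: Ac2O, Et3N, DMAP (cat.), CH2Cl2, 0 °C → rt; then DBU (3 equiv), rt → 40 °C
Reagents that add atoms: acetic anhydride, CC(=O)OC(C)=O (acetyl group of intermediate 16 only; lost again in the elimination)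
Why: Acetylation followed by E1cB elimination gives the conjugated (E)-benzylidene lactone, the usual outcome of aldol condensations of butyrolactones with aryl aldehydes; the geometry is not critical because only the face of the alkene decides the later C4 configuration, and C4 and C5 of the lactone are not acidic under these conditions.

Step 8
Reactants: 17 (3E,4R,5S)-5-[3,4-bis(benzyloxy)phenyl]-3-{[4-(benzyloxy)-3-methoxyphenyl]methylidene}-4-{[(triisopropylsilyl)oxy]methyl}dihydrofuran-2(3H)-one
Product: 18 (1S,2R,3E)-1-[3,4-bis(benzyloxy)phenyl]-3-{[4-(benzyloxy)-3-methoxyphenyl]methylidene}-2-{[(triisopropylsilyl)oxy]methyl}butane-1,4-diol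
Conditions: (i-Bu)2AlH (4.5 equiv), CH2Cl2, −78 → 0 °C; aq. potassium sodium tartrate
Reagents that add atoms: none
Why: Aluminium hydride 1,2-reduction of an α-alkylidene lactone through the lactol to the allylic 1,4-diol; (i-Bu)2AlH does not add in a conjugate sense, and silyl ether, benzyl ethers and both stereocentres are unaffected.

Step 9
Reactants: 18 (1S,2R,3E)-1-[3,4-bis(benzyloxy)phenyl]-3-{[4-(benzyloxy)-3-methoxyphenyl]methylidene}-2-{[(triisopropylsilyl)oxy]methyl}butane-1,4-diol
Product: 19 {[(2S,3R,4E)-2-[3,4-bis(benzyloxy)phenyl]-4-{[4-(benzyloxy)-3-methoxyphenyl]methylidene}oxolan-3-yl]methoxy}triisopropylsilane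
Conditions: PPh3 (1.3 equiv), DIAD (1.3 equiv), THF, 0 °C → rt
Reagents that add atoms: none
Why: Mitsunobu cyclodehydration: the oxyphosphonium ion forms at the unhindered primary allylic hydroxyl and is displaced by the benzylic hydroxyl in a 5-exo-tet SN2 closure, forming O1–C5; the C2–O bond is not broken, so C2 keeps its configuration.

Step 10
Reactants: 19 {[(2S,3R,4E)-2-[3,4-bis(benzyloxy)phenyl]-4-{[4-(benzyloxy)-3-methoxyphenyl]methylidene}oxolan-3-yl]methoxy}triisopropylsilane
Product: 20 [(2S,3R,4E)-2-[3,4-bis(benzyloxy)phenyl]-4-{[4-(benzyloxy)-3-methoxyphenyl]methylidene}oxolan-3-yl]methanol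
Conditions: n-Bu4NF (1.2 equiv), THF, 0 °C → rt
Reagents that add atoms: none
Why: Fluoride-induced cleavage of the silyl ether; nothing else in the molecule reacts with fluoride.

Step 11
Reactants: 20 [(2S,3R,4E)-2-[3,4-bis(benzyloxy)phenyl]-4-{[4-(benzyloxy)-3-methoxyphenyl]methylidene}oxolan-3-yl]methanol
Product: 21 [(2S,3R,4E)-2-[3,4-bis(benzyloxy)phenyl]-4-{[4-(benzyloxy)-3-methoxyphenyl]methylidene}oxolan-3-yl]methyl acetate
Conditions: Ac2O, pyridine, DMAP (cat.), CH2Cl2, 0 °C → rt
Reagents that add atoms: acetic anhydride, CC(=O)OC(C)=O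
Why: Acylation of the only free hydroxyl; all phenols are still benzylated, so no selectivity problem arises.

Step 12
Reactants: 21 [(2S,3R,4E)-2-[3,4-bis(benzyloxy)phenyl]-4-{[4-(benzyloxy)-3-methoxyphenyl]methylidene}oxolan-3-yl]methyl acetate
Product: 22 [(2S,3R,4R)-2-(3,4-dihydroxyphenyl)-4-(4-hydroxy-3-methoxybenzyl)oxolan-3-yl]methyl acetate (the target)
Conditions: H2 (1 atm), 10% Pd/C, EtOAc, rt
Reagents that add atoms: none
Why: Heterogeneous syn-hydrogenation of the exocyclic alkene from the face opposite the adjacent C3 acetoxymethyl arm (allylic strain with the benzylidene aryl group turns the arm out of the alkene plane, where it shields its own face), which places the new benzyl group cis to the arm and sets C4 as (4R). The three aryl benzyl ethers are hydrogenolysed in the same operation; neutral aprotic solvent and stopping after uptake of four equivalents of hydrogen are intended to spare the benzylic C2–O1 bond.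

## Compound list

1 | 3,4-dihydroxyphenylacetic acid | OC(=O)Cc1ccc(O)c(O)c1 | starting material
2 | benzyl 3,4-bis(benzyloxy)phenylacetate | O=C(Cc1ccc(OCc2ccccc2)c(OCc2ccccc2)c1)OCc1ccccc1 | intermediate (not isolated)
3 | 3,4-bis(benzyloxy)phenylacetic acid | OC(=O)Cc1ccc(OCc2ccccc2)c(OCc2ccccc2)c1 | intermediate
4 | (2S,5S)-2,5-dimethylpyrrolidine | C[C@H]1CC[C@H](C)N1 | starting material
5 | 3,4-bis(benzyloxy)phenylacetyl chloride | ClC(=O)Cc1ccc(OCc2ccccc2)c(OCc2ccccc2)c1 | intermediate (not isolated)
6 | 2-[3,4-bis(benzyloxy)phenyl]-1-[(2S,5S)-2,5-dimethylpyrrolidin-1-yl]ethan-1-one | C[C@H]1CC[C@H](C)N1C(=O)Cc1ccc(OCc2ccccc2)c(OCc2ccccc2)c1 | intermediate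
7 | allyl alcohol (prop-2-en-1-ol) | C=CCO | starting material
8 | triisopropyl(prop-2-en-1-yloxy)silane | C=CCO[Si](C(C)C)(C(C)C)C(C)C | intermediate
9 | (2S,5S)-1-{2-[3,4-bis(benzyloxy)phenyl]ethenylidene}-2,5-dimethylpyrrolidin-1-ium trifluoromethanesulfonate (keteniminium triflate) | C[C@H]1CC[C@H](C)[N+]1=C=Cc1ccc(OCc2ccccc2)c(OCc2ccccc2)c1.[O-]S(=O)(=O)C(F)(F)F | intermediate (not isolated)
10 | (2S,5S)-1-[(3S)-2-[3,4-bis(benzyloxy)phenyl]-3-{[(triisopropylsilyl)oxy]methyl}cyclobutylidene]-2,5-dimethylpyrrolidin-1-ium trifluoromethanesulfonate, epimers at the aryl-bearing carbon | C[C@H]1CC[C@H](C)[N+]1=C2C(c3ccc(OCc4ccccc4)c(OCc4ccccc4)c3)[C@@H](CO[Si](C(C)C)(C(C)C)C(C)C)C2.[O-]S(=O)(=O)C(F)(F)F | intermediate (not isolated)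
11 | (3S)-2-[3,4-bis(benzyloxy)phenyl]-3-{[(triisopropylsilyl)oxy]methyl}cyclobutan-1-one, cis/trans mixture at C2 | O=C1C(c2ccc(OCc3ccccc3)c(OCc3ccccc3)c2)[C@@H](CO[Si](C(C)C)(C(C)C)C(C)C)C1 | intermediate (not isolated)
12 | (2S,3S)-2-[3,4-bis(benzyloxy)phenyl]-3-{[(triisopropylsilyl)oxy]methyl}cyclobutan-1-one (trans) | O=C1[C@H](c2ccc(OCc3ccccc3)c(OCc3ccccc3)c2)[C@@H](CO[Si](C(C)C)(C(C)C)C(C)C)C1 | intermediate
13 | (4R,5S)-5-[3,4-bis(benzyloxy)phenyl]-4-{[(triisopropylsilyl)oxy]methyl}dihydrofuran-2(3H)-one (trans) | O=C1O[C@H](c2ccc(OCc3ccccc3)c(OCc3ccccc3)c2)[C@@H](CO[Si](C(C)C)(C(C)C)C(C)C)C1 | intermediate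
14 | 4-(benzyloxy)-3-methoxybenzaldehyde | COc1cc(C=O)ccc1OCc1ccccc1 | starting material
15 | (4R,5S)-5-[3,4-bis(benzyloxy)phenyl]-3-{[4-(benzyloxy)-3-methoxyphenyl](hydroxy)methyl}-4-{[(triisopropylsilyl)oxy]methyl}dihydrofuran-2(3H)-one, diastereomer mixture at C3 and the carbinol carbon | O=C1O[C@H](c2ccc(OCc3ccccc3)c(OCc3ccccc3)c2)[C@@H](CO[Si](C(C)C)(C(C)C)C(C)C)C1C(O)c1ccc(OCc2ccccc2)c(OC)c1 | intermediate
16 | acetate of 15 at the benzylic hydroxyl, diastereomer mixture | O=C1O[C@H](c2ccc(OCc3ccccc3)c(OCc3ccccc3)c2)[C@@H](CO[Si](C(C)C)(C(C)C)C(C)C)C1C(OC(C)=O)c1ccc(OCc2ccccc2)c(OC)c1 | intermediate (not isolated)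
17 | (3E,4R,5S)-5-[3,4-bis(benzyloxy)phenyl]-3-{[4-(benzyloxy)-3-methoxyphenyl]methylidene}-4-{[(triisopropylsilyl)oxy]methyl}dihydrofuran-2(3H)-one | O=C1O[C@H](c2ccc(OCc3ccccc3)c(OCc3ccccc3)c2)[C@@H](CO[Si](C(C)C)(C(C)C)C(C)C)/C1=C\c1ccc(OCc2ccccc2)c(OC)c1 | intermediate
18 | (1S,2R,3E)-1-[3,4-bis(benzyloxy)phenyl]-3-{[4-(benzyloxy)-3-methoxyphenyl]methylidene}-2-{[(triisopropylsilyl)oxy]methyl}butane-1,4-diol | O[C@H](c1ccc(OCc2ccccc2)c(OCc2ccccc2)c1)[C@@H](CO[Si](C(C)C)(C(C)C)C(C)C)/C(CO)=C\c1ccc(OCc2ccccc2)c(OC)c1 | intermediate
19 | {[(2S,3R,4E)-2-[3,4-bis(benzyloxy)phenyl]-4-{[4-(benzyloxy)-3-methoxyphenyl]methylidene}oxolan-3-yl]methoxy}triisopropylsilane | C1O[C@H](c2ccc(OCc3ccccc3)c(OCc3ccccc3)c2)[C@@H](CO[Si](C(C)C)(C(C)C)C(C)C)/C1=C\c1ccc(OCc2ccccc2)c(OC)c1 | intermediate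
20 | [(2S,3R,4E)-2-[3,4-bis(benzyloxy)phenyl]-4-{[4-(benzyloxy)-3-methoxyphenyl]methylidene}oxolan-3-yl]methanol | C1O[C@H](c2ccc(OCc3ccccc3)c(OCc3ccccc3)c2)[C@@H](CO)/C1=C\c1ccc(OCc2ccccc2)c(OC)c1 | intermediate
21 | [(2S,3R,4E)-2-[3,4-bis(benzyloxy)phenyl]-4-{[4-(benzyloxy)-3-methoxyphenyl]methylidene}oxolan-3-yl]methyl acetate | C1O[C@H](c2ccc(OCc3ccccc3)c(OCc3ccccc3)c2)[C@@H](COC(C)=O)/C1=C\c1ccc(OCc2ccccc2)c(OC)c1 | intermediate
22 | [(2S,3R,4R)-2-(3,4-dihydroxyphenyl)-4-(4-hydroxy-3-methoxybenzyl)oxolan-3-yl]methyl acetate | COc1cc(C[C@H]2CO[C@H](c3ccc(O)c(O)c3)[C@H]2COC(C)=O)ccc1O | target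

## Step count and least certain steps

Total: 12 steps. Longest linear sequence: 11 steps (1 to 22 through steps 1, 2 and 4–12); step 3 prepares the alkene partner in a side branch.

**Step 5 (key step).**
- What may go wrong: electrophilic attack of the peracid on the electron-rich bis(benzyloxy)phenyl ring, and acid-induced ionisation of the new benzylic lactone C–O bond by the carboxylic acid by-product (epimerisation at the aryl-bearing carbon, ring opening) if buffering is incomplete. The migration regiochemistry itself is secure.
- Fallback, from 12 back to 13: oxygen is inserted with a nucleophilic instead of an electrophilic oxidant. Hydroperoxide anion (30% H2O2, NaOH, THF/MeOH/H2O, 0 °C) adds only to the strained carbonyl and the same benzylic carbon migrates. Under the alkaline conditions the lactone is saponified, so after careful acidification to pH 5 the product is the hydroxy acid (3R,4S)-4-[3,4-bis(benzyloxy)phenyl]-4-hydroxy-3-{[(triisopropylsilyl)oxy]methyl}butanoic acid F1. This is closed in a separate neutral step (EDC·HCl, DMAP cat., CH2Cl2, rt) to 13.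

**Step 4.**
- What may go wrong: slow capture of the keteniminium ion 9 by the alkene 8, whose nucleophilicity is lowered by the allylic oxygen, so that self-condensation of 9 competes. The higher temperature then needed would also erode the face selectivity imposed by the auxiliary.
- Fallback, from 6 back to 13: a more nucleophilic two-carbon partner is used and the arm is unveiled later. With the same activation (Tf2O, 2,4,6-collidine, CH2Cl2, −20 → 40 °C, sealed vessel), excess 1,3-butadiene reacts at one double bond. Hydrolysis and DBU equilibration give (2S,3R)-2-[3,4-bis(benzyloxy)phenyl]-3-ethenylcyclobutan-1-one F2. Buffered mCPBA as in step 5 (the strained ketone reacts much faster than the monosubstituted alkene) gives (4R,5S)-5-[3,4-bis(benzyloxy)phenyl]-4-ethenyldihydrofuran-2(3H)-one F3. Oxidative cleavage (OsO4 cat., NaIO4, 2,6-lutidine, dioxane/H2O) gives (2S,3S)-2-[3,4-bis(benzyloxy)phenyl]-5-oxooxolane-3-carbaldehyde F4, which is reduced without purification (NaBH4, MeOH, −20 °C) to (4R,5S)-5-[3,4-bis(benzyloxy)phenyl]-4-(hydroxymethyl)dihydrofuran-2(3H)-one F5. Silylation (i-Pr3SiCl, imidazole, DMF) returns to 13.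

**Step 12.**
- What may go wrong: delivery of hydrogen to the wrong face of the alkene, because the C2 aryl group on the face opposite the C3 arm also hinders the catalyst; and reductive cleavage on palladium of the benzylic C2–O1 bond, or of the allylic C5–O1 bond before the alkene is saturated.
- Fallback, from 17 to 22: the C4 configuration is set by enolate protonation instead of at a catalyst surface, and debenzylation is left for a substrate without an alkene. Conjugate reduction of 17 with LiBH(s-Bu)3 (THF, −78 °C) gives the lactone enolate, which is protonated at −78 °C by 2,6-di-tert-butyl-4-methylphenol on the face away from the adjacent arm. This should give (3R,4R,5S)-5-[3,4-bis(benzyloxy)phenyl]-3-[4-(benzyloxy)-3-methoxybenzyl]-4-{[(triisopropylsilyl)oxy]methyl}dihydrofuran-2(3H)-one F6. LiAlH4 (THF, 0 °C) gives (1S,2R,3R)-1-[3,4-bis(benzyloxy)phenyl]-3-[4-(benzyloxy)-3-methoxybenzyl]-2-{[(triisopropylsilyl)oxy]methyl}butane-1,4-diol F7. Mitsunobu closure as in step 9 gives {[(2S,3R,4R)-2-[3,4-bis(benzyloxy)phenyl]-4-[4-(benzyloxy)-3-methoxybenzyl]oxolan-3-yl]methoxy}triisopropylsilane F8. n-Bu4NF gives [(2S,3R,4R)-2-[3,4-bis(benzyloxy)phenyl]-4-[4-(benzyloxy)-3-methoxybenzyl]oxolan-3-yl]methanol F9, and Ac2O/pyridine gives [(2S,3R,4R)-2-[3,4-bis(benzyloxy)phenyl]-4-[4-(benzyloxy)-3-methoxybenzyl]oxolan-3-yl]methyl acetate F10. Brief hydrogenolysis of the three benzyl ethers alone (H2, 10% Pd/C, EtOAc, rt) then gives 22; the exposure to palladium is shorter but not eliminated.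

**Step 9.**
- What may go wrong: activation of the secondary benzylic hydroxyl instead of the primary allylic one. Because the aryl group is electron-rich this leads to ionisation at C2 (loss of the 2,3-trans relationship, elimination); attack at the benzylidene carbon in an SN2' sense is a further possibility.
- Fallback, from 18 back to 19: the two events are separated so that the benzylic C–O bond is never activated. The primary allylic hydroxyl is sulfonylated selectively (TsCl 1.05 equiv, Et3N, DMAP cat., CH2Cl2, −20 °C) to (2E,3R,4S)-4-[3,4-bis(benzyloxy)phenyl]-2-{[4-(benzyloxy)-3-methoxyphenyl]methylidene}-4-hydroxy-3-{[(triisopropylsilyl)oxy]methyl}butyl 4-methylbenzenesulfonate F11. The ring is then closed by the benzylic alkoxide (NaH, THF, 0 °C, intramolecular Williamson etherification), which returns to 19.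

## Further compounds

F1 | step 5 | (3R,4S)-4-[3,4-bis(benzyloxy)phenyl]-4-hydroxy-3-{[(triisopropylsilyl)oxy]methyl}butanoic acid | O[C@H](c1ccc(OCc2ccccc2)c(OCc2ccccc2)c1)[C@@H](CO[Si](C(C)C)(C(C)C)C(C)C)CC(=O)O
F2 | step 4 | (2S,3R)-2-[3,4-bis(benzyloxy)phenyl]-3-ethenylcyclobutan-1-one | O=C1[C@H](c2ccc(OCc3ccccc3)c(OCc3ccccc3)c2)[C@@H](C=C)C1
F3 | step 4 | (4R,5S)-5-[3,4-bis(benzyloxy)phenyl]-4-ethenyldihydrofuran-2(3H)-one | O=C1O[C@H](c2ccc(OCc3ccccc3)c(OCc3ccccc3)c2)[C@@H](C=C)C1
F4 | step 4 | (2S,3S)-2-[3,4-bis(benzyloxy)phenyl]-5-oxooxolane-3-carbaldehyde | O=C1O[C@H](c2ccc(OCc3ccccc3)c(OCc3ccccc3)c2)[C@@H](C=O)C1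
F5 | step 4 | (4R,5S)-5-[3,4-bis(benzyloxy)phenyl]-4-(hydroxymethyl)dihydrofuran-2(3H)-one | O=C1O[C@H](c2ccc(OCc3ccccc3)c(OCc3ccccc3)c2)[C@@H](CO)C1
F6 | step 12 | (3R,4R,5S)-5-[3,4-bis(benzyloxy)phenyl]-3-[4-(benzyloxy)-3-methoxybenzyl]-4-{[(triisopropylsilyl)oxy]methyl}dihydrofuran-2(3H)-one | COc1cc(C[C@H]2C(=O)O[C@H](c3ccc(OCc4ccccc4)c(OCc4ccccc4)c3)[C@H]2CO[Si](C(C)C)(C(C)C)C(C)C)ccc1OCc1ccccc1
F7 | step 12 | (1S,2R,3R)-1-[3,4-bis(benzyloxy)phenyl]-3-[4-(benzyloxy)-3-methoxybenzyl]-2-{[(triisopropylsilyl)oxy]methyl}butane-1,4-diol | COc1cc(C[C@@H](CO)[C@H](CO[Si](C(C)C)(C(C)C)C(C)C)[C@H](O)c2ccc(OCc3ccccc3)c(OCc3ccccc3)c2)ccc1OCc1ccccc1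
F8 | step 12 | {[(2S,3R,4R)-2-[3,4-bis(benzyloxy)phenyl]-4-[4-(benzyloxy)-3-methoxybenzyl]oxolan-3-yl]methoxy}triisopropylsilane | COc1cc(C[C@H]2CO[C@H](c3ccc(OCc4ccccc4)c(OCc4ccccc4)c3)[C@H]2CO[Si](C(C)C)(C(C)C)C(C)C)ccc1OCc1ccccc1
F9 | step 12 | [(2S,3R,4R)-2-[3,4-bis(benzyloxy)phenyl]-4-[4-(benzyloxy)-3-methoxybenzyl]oxolan-3-yl]methanol | COc1cc(C[C@H]2CO[C@H](c3ccc(OCc4ccccc4)c(OCc4ccccc4)c3)[C@H]2CO)ccc1OCc1ccccc1
F10 | step 12 | [(2S,3R,4R)-2-[3,4-bis(benzyloxy)phenyl]-4-[4-(benzyloxy)-3-methoxybenzyl]oxolan-3-yl]methyl acetate | COc1cc(C[C@H]2CO[C@H](c3ccc(OCc4ccccc4)c(OCc4ccccc4)c3)[C@H]2COC(C)=O)ccc1OCc1ccccc1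
F11 | step 9 | (2E,3R,4S)-4-[3,4-bis(benzyloxy)phenyl]-2-{[4-(benzyloxy)-3-methoxyphenyl]methylidene}-4-hydroxy-3-{[(triisopropylsilyl)oxy]methyl}butyl 4-methylbenzenesulfonate | O[C@H](c1ccc(OCc2ccccc2)c(OCc2ccccc2)c1)[C@@H](CO[Si](C(C)C)(C(C)C)C(C)C)/C(COS(=O)(=O)c1ccc(C)cc1)=C\c1ccc(OCc2ccccc2)c(OC)c1
A1 | alternative 1 | (4R,5S)-5-[3,4-bis(benzyloxy)phenyl]-4-{[(tert-butyldimethylsilyl)oxy]methyl}-3-methylidenedihydrofuran-2(3H)-one | O=C1O[C@H](c2ccc(OCc3ccccc3)c(OCc3ccccc3)c2)[C@@H](CO[Si](C)(C)C(C)(C)C)C1=C
A2 | alternative 1 | 3,4-bis(benzyloxy)benzaldehyde | O=Cc1ccc(OCc2ccccc2)c(OCc2ccccc2)c1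
A3 | alternative 1 | ethyl (2Z)-4-[(tert-butyldimethylsilyl)oxy]-2-[(4,4,5,5-tetramethyl-1,3,2-dioxaborolan-2-yl)methyl]but-2-enoate | CCOC(=O)/C(CB1OC(C)(C)C(C)(C)O1)=C\CO[Si](C)(C)C(C)(C)C
A4 | alternative 2 | (3R,4R,5R)-3-[4-(benzyloxy)-3-methoxybenzyl]-4-{2-[3,4-bis(benzyloxy)phenyl]-1,3-dithian-2-yl}-5-{[(1R,2S,5R)-5-methyl-2-(propan-2-yl)cyclohexyl]oxy}dihydrofuran-2(3H)-one | C[C@@H]1CC[C@H]([C@@H](C1)O[C@@H]2OC(=O)[C@H](Cc3ccc(OCc4ccccc4)c(OC)c3)[C@H]2C5(c6ccc(OCc7ccccc7)c(OCc7ccccc7)c6)SCCCS5)C(C)C
A5 | alternative 2 | (5R)-5-{[(1R,2S,5R)-5-methyl-2-(propan-2-yl)cyclohexyl]oxy}furan-2(5H)-one | C[C@@H]1CC[C@H]([C@@H](C1)O[C@@H]2OC(=O)C=C2)C(C)C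
A6 | alternative 2 | 2-[3,4-bis(benzyloxy)phenyl]-1,3-dithiane | C1CSC(SC1)c1ccc(OCc2ccccc2)c(OCc2ccccc2)c1
A7 | alternative 2 | 4-(benzyloxy)-3-methoxybenzyl bromide | COc1cc(CBr)ccc1OCc1ccccc1
A8 | alternative 3 | [(2S,3R,4R)-2-[3-(benzyloxy)-4-hydroxyphenyl]-4-[4-(benzyloxy)-3-methoxybenzyl]oxolan-3-yl]methanol | COc1cc(C[C@H]2CO[C@H](c3ccc(O)c(OCc4ccccc4)c3)[C@H]2CO)ccc1OCc1ccccc1
A9 | alternative 3 | (2R,3R)-2-[3-(benzyloxy)-4-hydroxybenzyl]-3-[4-(benzyloxy)-3-methoxybenzyl]butane-1,4-diol | COc1cc(C[C@@H](CO)[C@H](CO)Cc2ccc(O)c(OCc3ccccc3)c2)ccc1OCc1ccccc1
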